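**Plan**

1.  Numbering used throughout: ring A is C1 (CH2OAc), C2 (H), C3 (CH3), C4 (H), C5 (OH), C6 (O‑aryl); ring B is C1′ (ether O), C4′ (prenyl), C5′ (OH), C6′ (CO2H); TBS = tert‑butyldimethylsilyl.
2.  Retrosynthesis: after removal of the acetate and the protecting groups, ring A is cut at C1–C2 and C3–C4, a [4+2] disconnection with a sulfinate as traceless leaving group. This gives a 2‑aryloxy‑3‑silyloxy diene (C4, C5, C6, C1 and the CH2O carbon) and 1‑(phenylsulfonyl)propyne (C2, C3 and the methyl group).
3.  Enabling feature: the ether carbon C6 of ring A lies between the hydroxyl carbon C5 and the oxymethyl‑bearing carbon C1, which is the O–CH2–C(=O) pattern of an aryloxyacetone. The diene is therefore cut at C6=C1 (aldol/dehydration with a silyloxyacetaldehyde) and at the O–CH2 bond (Williamson) to a ring B phenol and chloroacetone; ring B is cut at its C4′–CH2 bond (prenyl bromide).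
4.  Forward order: ring B is bought as methyl 2,6‑dihydroxybenzoate, C‑prenylated and etherified at its less hindered phenol. The dienyl chain is grown on that oxygen, and ring A is closed last by cycloaddition and aromatisation. Desilylation, saponification and an acetylation/partial deacetylation pair complete the target.
5.  Stereochemistry: the target has no stereocentre. The only stereochemical element of the route is the Z geometry of the C6=C1 enol‑ether double bond of the diene, set under thermodynamic control in the dehydration and erased on aromatisation.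

Key step: step 8

Remark: the target has no stereocentre and no stereogenic double bond, so it is a single achiral compound and no enantiocontrol is needed; all compounds marked as starting materials are taken to be commercially available.

**Route**

Step 1
Reactants: 1 methyl 2,6‑dihydroxybenzoate; 2 prenyl bromide (1‑bromo‑3‑methylbut‑2‑ene)
Product: 3 methyl 2,6‑dihydroxy‑3‑(3‑methylbut‑2‑en‑1‑yl)benzoate
Conditions: 1 (1.5 equiv), NaH (1.5 equiv), toluene, 0 °C; then 2 (1.0 equiv), 0 °C → rt
Reagents that add atoms: none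
Why: C‑alkylation of a sodium phenoxide held as a tight ion pair in a non‑polar solvent places the prenyl group ortho to the phenoxide oxygen, C3 being the only free ortho position (equivalent to C5 by symmetry), while the excess of 1 should hold back a second prenylation.

Step 2
Reactants: 3 methyl 2,6‑dihydroxy‑3‑(3‑methylbut‑2‑en‑1‑yl)benzoate; 4 chloroacetone
Product: 5 methyl 2‑hydroxy‑3‑(3‑methylbut‑2‑en‑1‑yl)‑6‑(2‑oxopropoxy)benzoate
Conditions: 4 (1.2 equiv), K2CO3 (1.5 equiv), KI (cat.), acetone, 50 °C
Reagents that add atoms: none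
Why: Williamson ether synthesis in which the C6 hydroxyl, flanked by only one substituent, should react ahead of the C2 hydroxyl wedged between the ester and the prenyl group, the remaining hydrogen‑bonded phenol and the mild carbonate base guarding against double alkylation and against Claisen‑type closure onto the ester.

Step 3
Reactants: 5 methyl 2‑hydroxy‑3‑(3‑methylbut‑2‑en‑1‑yl)‑6‑(2‑oxopropoxy)benzoate
Product: 6 methyl 2‑(TBSO)‑3‑(3‑methylbut‑2‑en‑1‑yl)‑6‑{[2‑(TBSO)prop‑1‑en‑1‑yl]oxy}benzoate (E/Z mixture at the enol ether)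
Conditions: TBSOTf (2.4 equiv), Et3N (4 equiv), CH2Cl2, 0 °C → rt
Reagents that add atoms: tert‑butyldimethylsilyl trifluoromethanesulfonate (TBSOTf), CC(C)(C)[Si](C)(C)OS(=O)(=O)C(F)(F)F
Why: Silyl triflate/amine silylation caps the phenol and turns the ketone into its silyl enol ether under equilibrating conditions, which should enolise toward the aryloxy‑bearing CH2 because it is the more acidic site and leads to the more substituted, oxygen‑conjugated double bond, the alkene geometry of 6 being irrelevant for the next step.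

Step 4
Reactants: 6 bis‑silyl enol ether from step 3; 7 (tert‑butyldimethylsilyloxy)acetaldehyde
Product: 8 methyl 2‑(TBSO)‑6‑{[5‑(TBSO)‑4‑hydroxy‑2‑oxopentan‑3‑yl]oxy}‑3‑(3‑methylbut‑2‑en‑1‑yl)benzoate (racemic diastereomer mixture)
Conditions: 7 (1.3 equiv), BF3·OEt2 (1.2 equiv), CH2Cl2, −78 °C; aq. NaHCO3
Reagents that add atoms: none
Why: Mukaiyama aldol addition of the enol silane to the BF3‑activated aldehyde forms the C–C bond at the aryloxy‑bearing carbon only, and the two new stereocentres, formed without control as a diastereomer mixture, are both erased in step 5.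

Step 5
Reactants: 8 aldol adduct from step 4
Product: 10 methyl 2‑(TBSO)‑6‑({(3Z)‑5‑(TBSO)‑2‑oxopent‑3‑en‑3‑yl}oxy)‑3‑(3‑methylbut‑2‑en‑1‑yl)benzoate, via mesylate 9 (not isolated)
Conditions: MsCl (1.5 equiv), Et3N (3 equiv), CH2Cl2, 0 °C; then DBU (2 equiv), 0 °C → rt
Reagents that add atoms: none
Why: Mesylation followed by E1cB elimination through the ketone enolate gives the conjugated enone, for which the Z isomer (CH2OTBS trans to the acetyl group, cis to the aryloxy group) is expected to be thermodynamically preferred because it avoids allylic strain with the acetyl group; any E isomer can be removed or re‑equilibrated with catalytic iodine.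

Step 6
Reactants: 10 (Z)‑enone from step 5
Product: 11 methyl 6‑({(3Z)‑2,5‑bis(TBSO)penta‑1,3‑dien‑3‑yl}oxy)‑2‑(TBSO)‑3‑(3‑methylbut‑2‑en‑1‑yl)benzoate
Conditions: TBSOTf (1.3 equiv), Et3N (2.5 equiv), Et2O, 0 °C
Reagents that add atoms: tert‑butyldimethylsilyl trifluoromethanesulfonate (TBSOTf), CC(C)(C)[Si](C)(C)OS(=O)(=O)C(F)(F)F
Why: Silyl triflate/amine enolisation of the methyl ketone at its α′ methyl group (kinetic deprotonation of the O‑silylated enone) gives the cross‑conjugated 2‑silyloxy diene, a standard preparation of such dienes from α,β‑unsaturated methyl ketones, with the Z double bond untouched.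

Step 7
Reactants: 12 1‑(trimethylsilyl)propyne; 13 benzenesulfonyl chloride
Product: 14 1‑(phenylsulfonyl)prop‑1‑yne
Conditions: AlCl3 (1.1 equiv), CH2Cl2, 0 °C → rt; aq. HCl
Reagents that add atoms: none
Why: Friedel–Crafts‑type sulfonylation of an alkynylsilane: the AlCl3‑activated sulfonyl chloride attacks the silicon‑bearing carbon, the developing vinyl cation being stabilised β to silicon, and loss of the silyl group as Me3SiCl restores the triple bond.

Step 8
Reactants: 11 (Z)‑2‑aryloxy‑3‑silyloxy diene from step 6; 14 1‑(phenylsulfonyl)prop‑1‑yne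
Product: 17 methyl 2‑(TBSO)‑6‑[2‑(TBSO)‑6‑(TBSO‑methyl)‑4‑methylphenoxy]‑3‑(3‑methylbut‑2‑en‑1‑yl)benzoate, via cyclohexa‑1,4‑diene cycloadduct 15 (not isolated), via allylic sulfone 16 (not isolated)
Conditions: 14 (1.5 equiv), BHT (cat.), toluene, 110–130 °C (sealed tube); then DBU (3 equiv), rt
Reagents that add atoms: none
Why: A concerted but asynchronous [4+2] cycloaddition between the s‑cis diene and the alkynyl sulfone forms C1–C2 and C3–C4 and gives the 1,4‑cyclohexadiene 15; DBU then removes a doubly allylic C4 hydrogen, reprotonation at C2 gives the allylic sulfone 16, and E1cB‑type loss of benzenesulfinate across C1–C2 aromatises ring A. The closest known reaction type is the Diels–Alder benzannulation of 2‑silyloxy dienes with acetylenic sulfones followed by base‑induced elimination of sulfinic acid. Ring A is closed by intermolecular [4+2] annulation, four ring carbons (C4, C5, C6, C1) coming from the diene and two (C2, C3) from the dienophile. No stereocentre is created in the product, the sp3 centres of 15 and 16 being transient and removed on aromatisation. The step needs regioselectivity, which the diene secures: the silyloxy group at C5 is a stronger donor than the aryloxy group at C6, whose lone pair is shared with an ester‑bearing arene, and the alkyl substituent at C1 reinforces it, so the unsubstituted terminus C4 should carry the larger HOMO coefficient and bond to the methyl‑bearing β‑carbon of the sulfone, which puts CH3 on C3 and the leaving group on C2. It also needs a diene able to reach the s‑cis conformation, which the Z geometry fixed in step 5 provides by keeping CH2OTBS on the outside of the diene.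

Step 9
Reactants: 17 tris‑silyl diaryl ether methyl ester from step 8
Product: 18 methyl 2‑hydroxy‑6‑[2‑hydroxy‑6‑(hydroxymethyl)‑4‑methylphenoxy]‑3‑(3‑methylbut‑2‑en‑1‑yl)benzoate
Conditions: TBAF (4 equiv), THF, 0 °C → rt; aq. NH4Cl
Reagents that add atoms: none
Why: Fluoride‑induced cleavage of silyl ethers, driven by the strength of the Si–F bond, frees both phenols and the benzylic alcohol while the hindered methyl ester stays intact.

Step 10
Reactants: 18 triol methyl ester from step 9
Product: 19 2‑hydroxy‑6‑[2‑hydroxy‑6‑(hydroxymethyl)‑4‑methylphenoxy]‑3‑(3‑methylbut‑2‑en‑1‑yl)benzoic acid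
Conditions: KOH (10 equiv), MeOH/H2O (3:1), 75 °C, Ar; then 1 M HCl, 0 °C, to pH 3
Reagents that add atoms: potassium hydroxide, [K+].[OH-]
Why: Saponification of the di‑ortho‑substituted, hydrogen‑bonded salicylate needs forcing alkaline conditions, which the diaryl ether, the prenyl group, the phenols and the benzylic alcohol should tolerate when air is excluded, and cold, brief acidification avoids acid‑mediated chroman formation from the ortho‑prenyl phenol.

Step 11
Reactants: 19 triol acid from step 10
Product: 20 2‑acetoxy‑6‑[2‑acetoxy‑6‑(acetoxymethyl)‑4‑methylphenoxy]‑3‑(3‑methylbut‑2‑en‑1‑yl)benzoic acid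
Conditions: Ac2O (8 equiv), pyridine, DMAP (cat.), 0 °C → rt; aq. work‑up
Reagents that add atoms: acetic anhydride, CC(=O)OC(C)=O
Why: DMAP‑catalysed acylation with acetic anhydride acetylates the primary alcohol and the phenols alike (complete acetylation of the hindered ring B phenol is not required because all aryl acetates are removed in step 12), and the acid is recovered free after aqueous work‑up.

Step 12
Reactants: 20 triacetate acid from step 11
Product: 21 7‑O‑acetylsecopenicillide C
Conditions: NH4OAc (10 equiv), MeOH/H2O (4:1), rt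
Reagents that add atoms: none
Why: Chemoselective methanolysis of aryl acetates: the phenoxide leaving groups make the two aryl acetates far more reactive toward mild ammonium acetate‑promoted transesterification than the alkyl acetate, so the benzylic acetate should remain.

**Compound list**

1 | methyl 2,6‑dihydroxybenzoate | COC(=O)c1c(O)cccc1O | starting material
2 | prenyl bromide (1‑bromo‑3‑methylbut‑2‑ene) | CC(C)=CCBr | starting material
3 | methyl 2,6‑dihydroxy‑3‑(3‑methylbut‑2‑en‑1‑yl)benzoate | COC(=O)c1c(O)ccc(CC=C(C)C)c1O | intermediate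
4 | chloroacetone | CC(=O)CCl | starting material
5 | methyl 2‑hydroxy‑3‑(3‑methylbut‑2‑en‑1‑yl)‑6‑(2‑oxopropoxy)benzoate | CC(=O)COc1ccc(CC=C(C)C)c(O)c1C(=O)OC | intermediate
6 | methyl 2‑(TBSO)‑3‑(3‑methylbut‑2‑en‑1‑yl)‑6‑{[2‑(TBSO)prop‑1‑en‑1‑yl]oxy}benzoate, E/Z mixture at the enol ether | CC(O[Si](C)(C)C(C)(C)C)=COc1ccc(CC=C(C)C)c(O[Si](C)(C)C(C)(C)C)c1C(=O)OC | intermediate
7 | (tert‑butyldimethylsilyloxy)acetaldehyde | O=CCO[Si](C)(C)C(C)(C)C | starting material
8 | methyl 2‑(TBSO)‑6‑{[5‑(TBSO)‑4‑hydroxy‑2‑oxopentan‑3‑yl]oxy}‑3‑(3‑methylbut‑2‑en‑1‑yl)benzoate, racemic diastereomer mixture | CC(=O)C(Oc1ccc(CC=C(C)C)c(O[Si](C)(C)C(C)(C)C)c1C(=O)OC)C(O)CO[Si](C)(C)C(C)(C)C | intermediate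
9 | mesylate of 8 (4‑methanesulfonyloxy in place of 4‑hydroxy; diastereomer mixture; not isolated) | CC(=O)C(Oc1ccc(CC=C(C)C)c(O[Si](C)(C)C(C)(C)C)c1C(=O)OC)C(OS(C)(=O)=O)CO[Si](C)(C)C(C)(C)C | intermediate
10 | methyl 2‑(TBSO)‑6‑({(3Z)‑5‑(TBSO)‑2‑oxopent‑3‑en‑3‑yl}oxy)‑3‑(3‑methylbut‑2‑en‑1‑yl)benzoate | CC(=O)/C(Oc1ccc(CC=C(C)C)c(O[Si](C)(C)C(C)(C)C)c1C(=O)OC)=C/CO[Si](C)(C)C(C)(C)C | intermediate
11 | methyl 6‑({(3Z)‑2,5‑bis(TBSO)penta‑1,3‑dien‑3‑yl}oxy)‑2‑(TBSO)‑3‑(3‑methylbut‑2‑en‑1‑yl)benzoate | C=C(O[Si](C)(C)C(C)(C)C)/C(Oc1ccc(CC=C(C)C)c(O[Si](C)(C)C(C)(C)C)c1C(=O)OC)=C/CO[Si](C)(C)C(C)(C)C | intermediate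
12 | 1‑(trimethylsilyl)propyne | CC#C[Si](C)(C)C | starting material
13 | benzenesulfonyl chloride | O=S(=O)(Cl)c1ccccc1 | starting material
14 | 1‑(phenylsulfonyl)prop‑1‑yne | CC#CS(=O)(=O)c1ccccc1 | intermediate
15 | cycloadduct: ring A as cyclohexa‑1,4‑diene (C2=C3 and C5=C6), sp3 C1 (H, CH2OTBS) and C4 (H2), PhSO2 on C2, CH3 on C3, OTBS on C5, ring B aryloxy on C6; racemic; not isolated | CC1=C(S(=O)(=O)c2ccccc2)C(CO[Si](C)(C)C(C)(C)C)C(Oc2ccc(CC=C(C)C)c(O[Si](C)(C)C(C)(C)C)c2C(=O)OC)=C(O[Si](C)(C)C(C)(C)C)C1 | intermediate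
16 | isomerised allylic sulfone: ring A as cyclohexa‑1,3‑diene (C3=C4 and C5=C6), sp3 C1 (H, CH2OTBS) and C2 (H, SO2Ph); racemic diastereomer mixture; not isolated | CC1=CC(O[Si](C)(C)C(C)(C)C)=C(Oc2ccc(CC=C(C)C)c(O[Si](C)(C)C(C)(C)C)c2C(=O)OC)C(CO[Si](C)(C)C(C)(C)C)C1S(=O)(=O)c3ccccc3 | intermediate
17 | methyl 2‑(TBSO)‑6‑[2‑(TBSO)‑6‑(TBSO‑methyl)‑4‑methylphenoxy]‑3‑(3‑methylbut‑2‑en‑1‑yl)benzoate | CC(C)(C)[Si](C)(C)OCc1cc(C)cc(O[Si](C)(C)C(C)(C)C)c1Oc1ccc(CC=C(C)C)c(O[Si](C)(C)C(C)(C)C)c1C(=O)OC | intermediate
18 | methyl 2‑hydroxy‑6‑[2‑hydroxy‑6‑(hydroxymethyl)‑4‑methylphenoxy]‑3‑(3‑methylbut‑2‑en‑1‑yl)benzoate | OCc1cc(C)cc(O)c1Oc1ccc(CC=C(C)C)c(O)c1C(=O)OC | intermediate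
19 | 2‑hydroxy‑6‑[2‑hydroxy‑6‑(hydroxymethyl)‑4‑methylphenoxy]‑3‑(3‑methylbut‑2‑en‑1‑yl)benzoic acid | OCc1cc(C)cc(O)c1Oc1ccc(CC=C(C)C)c(O)c1C(=O)O | intermediate
20 | 2‑acetoxy‑6‑[2‑acetoxy‑6‑(acetoxymethyl)‑4‑methylphenoxy]‑3‑(3‑methylbut‑2‑en‑1‑yl)benzoic acid | CC(=O)OCc1cc(C)cc(OC(C)=O)c1Oc1ccc(CC=C(C)C)c(OC(C)=O)c1C(=O)O | intermediate
21 | 7‑O‑acetylsecopenicillide C | CC(=O)OCc1cc(C)cc(O)c1Oc1ccc(CC=C(C)C)c(O)c1C(=O)O | target

**Step count and risks**

Total step count: 12. Longest linear sequence: 11 steps (from 1 through steps 1–6 and 8–12); step 7 is a one‑step side branch.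

Steps most likely to fail:

Step 8. The cycloaddition may be too slow with the β‑methyl‑substituted alkynyl sulfone at temperatures that the silyl dienol ether survives, or the competing aryloxy donor may erode the regiocontrol. The fallback sets out from 11 and replaces the alkyne by its allene isomer. Commercial phenyl prop‑2‑yn‑1‑yl sulfone is isomerised with catalytic Et3N in CH2Cl2 to 1‑(phenylsulfonyl)propa‑1,2‑diene F1, whose sulfonyl‑substituted double bond is a far more reactive dienophile and an established propyne equivalent. 11 and F1 in toluene at 40–60 °C should give the exocyclic‑methylene cycloadduct F2, the diene terminus C4 bonding to the electrophilic central allene carbon. DBU then moves the exocyclic double bond into the ring, which gives the vinyl sulfone 15, and the sequence runs on through 16 to come back to the route at 17.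

Step 3. Enolisation may take place toward the methyl group and not toward the aryloxy‑bearing carbon, which would carry the aldol bond of step 4 to the wrong α‑carbon. The fallback sets out from 3 and fixes the site by a phosphonate. Rh2(OAc)4‑catalysed O–H insertion of dimethyl (1‑diazo‑2‑oxopropyl)phosphonate (toluene, 80 °C) into the less hindered phenol should give methyl 6‑{[1‑(dimethoxyphosphoryl)‑2‑oxopropyl]oxy}‑2‑hydroxy‑3‑(3‑methylbut‑2‑en‑1‑yl)benzoate F3, which has a single acidic position. Horner–Wadsworth–Emmons olefination of F3 with 7 (LiCl, DBU, MeCN, rt) should then give methyl 2‑hydroxy‑6‑({(3Z)‑5‑(TBSO)‑2‑oxopent‑3‑en‑3‑yl}oxy)‑3‑(3‑methylbut‑2‑en‑1‑yl)benzoate F4, with the double bond necessarily at the aryloxy carbon. TBSOTf (2.5 equiv) and Et3N silylate the phenol and enolise the methyl ketone in one operation, and the fallback comes back to the route at 11.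

Step 2. Discrimination between the two hydrogen‑bonded phenols may be insufficient, with alkylation at the C2 hydroxyl or at both. The fallback sets out from 1 and introduces the two substituents in the reverse order. The symmetric diol 1 is monoalkylated with 4 (K2CO3, acetone, 50 °C) to methyl 2‑hydroxy‑6‑(2‑oxopropoxy)benzoate F5, where no site question arises. The remaining phenol is O‑prenylated with 2 (K2CO3, acetone, reflux) to methyl 2‑[(3‑methylbut‑2‑en‑1‑yl)oxy]‑6‑(2‑oxopropoxy)benzoate F6. Montmorillonite K10 in CH2Cl2 at rt then shifts the prenyl group from oxygen to the adjacent free ring carbon (a formal [1,3] shift through a tight allyl cation–phenol pair). This places the prenyl group next to the oxygen that stays free and comes back to the route at 5.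

**Further compounds**

F1 | step 8 | 1‑(phenylsulfonyl)propa‑1,2‑diene | C=C=CS(=O)(=O)c1ccccc1
F2 | step 8 | allene cycloadduct: ring A as cyclohexene (C5=C6) with exocyclic methylene on C3, sp3 C1 (H, CH2OTBS), C2 (H, SO2Ph) and C4 (H2); racemic diastereomer mixture | C=C1CC(O[Si](C)(C)C(C)(C)C)=C(Oc2ccc(CC=C(C)C)c(O[Si](C)(C)C(C)(C)C)c2C(=O)OC)C(CO[Si](C)(C)C(C)(C)C)C1S(=O)(=O)c3ccccc3
F3 | step 3 | methyl 6‑{[1‑(dimethoxyphosphoryl)‑2‑oxopropyl]oxy}‑2‑hydroxy‑3‑(3‑methylbut‑2‑en‑1‑yl)benzoate (racemic) | CC(=O)C(Oc1ccc(CC=C(C)C)c(O)c1C(=O)OC)P(=O)(OC)OC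
F4 | step 3 | methyl 2‑hydroxy‑6‑({(3Z)‑5‑(TBSO)‑2‑oxopent‑3‑en‑3‑yl}oxy)‑3‑(3‑methylbut‑2‑en‑1‑yl)benzoate | CC(=O)/C(Oc1ccc(CC=C(C)C)c(O)c1C(=O)OC)=C/CO[Si](C)(C)C(C)(C)C
F5 | step 2 | methyl 2‑hydroxy‑6‑(2‑oxopropoxy)benzoate | CC(=O)COc1cccc(O)c1C(=O)OC
F6 | step 2 | methyl 2‑[(3‑methylbut‑2‑en‑1‑yl)oxy]‑6‑(2‑oxopropoxy)benzoate | CC(=O)COc1cccc(OCC=C(C)C)c1C(=O)OC
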